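## Structural features

The target is a depside with no stereocentre, so every problem is one of regiochemistry and chemoselectivity. Two benzene rings are joined by a single aryl ester that runs from the carboxyl carbon of ring A (a 2-hydroxy-4-methoxy-6-pentylbenzoyl unit) to O-4 of ring B (a 2-methoxy-6-propylbenzoic acid). Both rings show the resorcylate pattern: a carboxyl carbon at C1 between an oxygen at C2 and an n-alkyl chain at C6, with a second oxygen at C4. The fragile parts are the inter-ring aryl ester, an activated ester that hydroxide, alkoxide or amine nucleophiles would cleave, and the free, electron-rich, di-ortho-substituted acid of ring B, which can decarboxylate in hot acid; both carboxyl carbons are also sterically shielded. The real difficulty lies in ring B, whose two meta oxygens must end differently, O-2 as the methyl ether beside the carboxyl and O-4 as the acylated oxygen, while C1 carries the acid and C6 the propyl chain. Ring A is easier, because it is 5-pentylresorcinol plus one carbon, and its two oxygens differ by themselves once C1 bears a carbonyl group, one being chelated and the other not. The key step exploits the fact that O-2 and O-4 of ring B can come from different reactants: a vinylketene carbonyl delivers the free C2 hydroxyl, an ynol silyl ether delivers the C4 silyl ether, and the alkene of the ketene precursor brings C1 with its carboxyl and C6 with its propyl group, so that forming C5–C6, C4–C5, C2–C3 and C1–C2 closes ring B with all four substituents in place.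

## Logic of the disconnections

29 to 28. The two benzyl–oxygen bonds are cut together, one in the ether on the ring A phenol and one in the ester on the ring B carboxyl. The cut is placed last because one neutral hydrogenolysis then frees both groups without touching the inter-ring aryl ester or the acid that is prone to decarboxylation. The gain is that neither half needs a separate deprotection. The demand is that both masks are benzyl from the outset, so the ring B carboxyl is carried as a benzyl ester through the whole sequence.

28 to 20 and 26. The carbonyl–oxygen bond of the depside ester is cut. This divides the molecule into two halves of similar size and makes the route convergent. The forward step, which runs through 27, must transfer a di-ortho-substituted acyl group to a phenol, so 20 may offer only one free hydroxyl and 26 must have its ortho hydroxyl masked.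

20 to 19 to 18. The O–Si bond at O-4 and then the O–CH3 bond at O-2 are cut. Methylation is done while O-4 is still silylated, so the difference between the two oxygens that the ring synthesis creates passes directly into the final substitution and no selective handling of a resorcinol is needed. The demand is that the silyl ether survives the base-mediated methylation of a chelated phenol.

18 to 10 and 13. Ring B is opened at C5–C6, C4–C5, C2–C3 and C1–C2. A tetrasubstituted arene with two unlike meta oxygens becomes an open-chain diazo ketone and a two-carbon ynol ether, each of which holds its substituents by connectivity alone. The forward cascade, which passes through 14, 15, 16 and 17, needs the E alkene in 10 and a union of ketene and alkyne that is strictly controlled by polarity.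

10 to 7. The carbon–nitrogen bond of the diazo group is cut, so the diazo function is placed on a methyl ketone by diazo transfer, by way of 8 and 9. The route through an acid chloride and the simplest diazoalkane is set aside, because that reagent is explosive and toxic and, as a 1,3-dipole, would add to the alkene of this substrate, which two carbonyl groups activate. The gain is a nitrogen-free precursor that can be stored. The demand is clean kinetic enolization at the methyl group.

7 to 5 and 6. The C2=C3 double bond is cut, which assigns the alkene to a carbonyl olefination and splits the chain into a six-carbon and a two-carbon piece. The demand is that the olefination delivers the E isomer, with the acyl group trans to the ester.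

5 to 1 and 2. The bond between the ylide carbon and the acetyl carbon is cut, by way of 3 and 4. This reduces the branched keto ylide to two commodity chemicals. The demand is acylation of the ylide on carbon, with a second equivalent of 3 serving as the base.

13 to 11. The O–Si bond is cut back to 12, and behind 12 the two C–Br bonds and the C–OEt bond of 11 are restored. The gain is that the two-carbon ynol unit comes from a cheap ester. The demand is silylation on oxygen and not on carbon.

26 to 25 to 24 to 23 to 21. Read backwards, these are a lowering of the oxidation level at the carboxyl carbon, then the cutting of the O–benzyl bond, the O–methyl bond and the ring–formyl bond, the last by way of 22. Ring A is thereby reduced to purchasable 21. The demand is that formylation takes the position between one hydroxyl and the pentyl chain, and that the difference between the chelated and the free hydroxyl of 23 directs methylation to O-4.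

## Other disconnections considered

Alternative 1: This plan cuts three bonds around ring A at once: C6–pentyl, C1–carbonyl and the carbonyl–oxygen bond of the depside.
- Forward step: 2-(benzyloxy)-1-iodo-4-methoxybenzene A1, 1-iodopentane A2 and the O-formate of 20, benzyl 4-(formyloxy)-2-methoxy-6-propylbenzoate A3, would be combined under Catellani conditions with Pd(OAc)2 and the strained bicyclic alkene mediator. Zerovalent palladium inserts into the carbon–iodine bond of A1, the alkene mediator relays the metal to the free ortho position, A2 alkylates the palladacycle through a tetravalent palladium intermediate, and after extrusion of the mediator the aryl–palladium bond is terminated by the carbonyl unit and the phenoxide that A3 releases under base. The product would be benzyl 4-{[2-(benzyloxy)-4-methoxy-6-pentylbenzoyl]oxy}-2-methoxy-6-propylbenzoate A4, the dibenzyl-protected depside, which is the same compound as 28.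
- In favour: three bonds form in one operation, ring A comes from the simple iodoarene A1 and not in four steps from 21, and the endgame after A4 is the same hydrogenolysis.
- Against: termination of an ortho alkylation by aryloxycarbonylation from a formate is not an established mode of this manifold. The di-ortho-substituted acylpalladium must be captured by a weakly nucleophilic phenoxide faster than it decarbonylates, and carbonylation before alkylation, direct C–O coupling and β-hydride loss from the pentyl–palladium species all compete. A3 still requires 20, so ring B is not spared.
- Comparison: on step economy this alternative is the better, by about three steps. On protecting-group logic and on the final step it is the equal. On mechanistic security it is clearly weaker, and structurally it addresses ring A, which is not where the oxygen-differentiation problem lies.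

Alternative 2: This plan cuts ring A bond C1–C6.
- Forward step: the open-chain 6-(2,4-dioxononyl)-2,2-dimethyl-4H-1,3-dioxin-4-one A5 would cyclize under a mild amine base by attack of dioxinone C5 on the pentyl ketone, followed by dehydration, to give 7-hydroxy-2,2-dimethyl-5-pentyl-4H-1,3-benzodioxin-4-one A6. O-Methylation of A6 would give 7-methoxy-2,2-dimethyl-5-pentyl-4H-1,3-benzodioxin-4-one A7, which the phenoxide of 20 could open to the depside skeleton with the ring A ortho hydroxyl already free.
- In favour: the ring A carboxyl and ortho oxygen are masked together as one acetonide in A6, so ring A needs no benzyl ether. The chemistry is ionic and mild, with no diazo compound and no photochemistry, so on hazard this alternative is the better. Regiochemistry follows from chain connectivity, which makes it the equal of the chosen plan on that point.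
- Against: A5 is a sensitive tricarbonyl that takes several steps of dioxinone enolate acylation, while the ring A pattern is available from 21 in four routine steps. Opening of A7 by a phenoxide exchanges one aryloxide for another at a di-ortho-substituted carbonyl and may be slow or reversible. The plan does not touch ring B.
- Comparison: it forms one ring bond where the chosen step forms four, and it is not shorter overall.

Alternative 3: This plan cuts the C6–propyl and C1–carboxyl bonds of ring B.
- Forward step: (3-fluoro-5-methoxyphenoxy)triisopropylsilane A8 would be lithiated between fluorine and methoxy by an alkyllithium base. Loss of fluoride gives an aryne, propylmagnesium bromide A9 adds at the carbon remote from the methoxy group (C6), and the resulting C1 arylmagnesium is carboxylated to 2-methoxy-6-propyl-4-(triisopropylsilyloxy)benzoic acid A10.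
- In favour: ring B is reached in about two steps from a purchasable fluorophenol, with the methyl ether in place and O-4 already distinguished as a silyl ether in A8. There is no diazo compound and no photolysis. Addition to a 3-alkoxyaryne distal to the alkoxy group is a dependable regiochemical rule. On step economy, and arguably on safety, this alternative is the better.
- Against: A8 has three ring positions that are each flanked by two ortho-directing groups, so the site of lithiation is a matter of competition. The aryne must be intercepted by A9 faster than by the alkyllithium or the aryllithium. A10 is a free acid that needs benzyl esterification and desilylation before coupling, which returns part of the saving.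
- Comparison: the chosen plan is the equal in how it differentiates the two oxygens. It is better in that every substituent position follows from the connectivity of acyclic precursors and not from competing directing effects on a polyfunctional arene.

Key step: step 5

## Route

Remark on the chemistry: ring B is numbered C1 carboxyl, C2 methoxy, C4 acyloxy, C6 propyl; (E) in 10 means diazoacetyl trans to the ester.
Remark on the chemistry: 6 is taken as a purchasable reagent, cracked from its hydrate or oligomer by distillation before use.
Remark on the chemistry: 13 is used as a distilled stock that may carry inert ethoxytriisopropylsilane; 10 is handled in solution, cold and shielded from light.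

Step 1
Reactants: 1 butyltriphenylphosphonium bromide (2 equiv); 2 acetyl chloride (1 equiv)
Product: 5 3-(triphenylphosphoranylidene)hexan-2-one, via butylidenetriphenylphosphorane 3 (not isolated), via (2-oxohexan-3-yl)triphenylphosphonium chloride 4 (not isolated)
Conditions: NaN(SiMe3)2 (2 equiv), THF, 0 °C; then 2, −78 °C to rt
Reagents that add atoms: none
Why: C-Acylation of a nonstabilized ylide by an acid chloride with transylidation: 3 attacks 2 to give 4, which the second equivalent of 3 deprotonates to the keto-stabilized ylide 5. The phosphonium salt regenerated in this way can be recovered.

Step 2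
Reactants: 5 3-(triphenylphosphoranylidene)hexan-2-one; 6 benzyl glyoxylate
Product: 7 benzyl (E)-3-acetylhex-2-enoate
Conditions: toluene, 80 °C
Reagents that add atoms: none
Why: Wittig olefination of a very electrophilic aldehyde with an α-branched stabilized ylide. Such ylides place the aldehyde substituent, here the ester, trans to the ylide carbonyl, so the E alkene should predominate and any Z isomer can be removed by chromatography.

Step 3
Reactants: 7 benzyl (E)-3-acetylhex-2-enoate
Product: 10 benzyl (E)-3-(2-diazoacetyl)hex-2-enoate, via lithium dienolate 8 (not isolated), via trifluoroacetyl diketone 9 (not isolated)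
Conditions: LiN(SiMe3)2, THF, −78 °C; CF3CO2CH2CF3, −78 °C; then 4-acetamidobenzenesulfonyl azide, Et3N, H2O, MeCN, rt
Reagents that add atoms: 4-acetamidobenzenesulfonyl azide, CC(=O)Nc1ccc(cc1)S(=O)(=O)N=[N+]=[N-]
Why: Detrifluoroacetylative diazo transfer: kinetic enolization of the methyl group, the only enolizable position next to the ketone, and Claisen trifluoroacetylation give 9, whose activated methylene accepts the diazo group with loss of the trifluoroacetyl group as an N-acylsulfonamide. This is the standard entry to α-diazo enones; it avoids a hazardous diazoalkane that would also add as a dipole to the doubly activated alkene, and a bench-stable sulfonyl azide is chosen for the same reason.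

Step 4
Reactants: 11 ethyl dibromoacetate
Product: 13 triisopropylsiloxyethyne, via lithium ethynolate 12 (not isolated)
Conditions: lithium 4,4'-di-tert-butylbiphenylide (4.4 equiv), THF, −78 °C, 11 added to the reductant, then 0 °C; iPr3SiOTf (2.2 equiv), −78 °C to rt; bulb-to-bulb distillation
Reagents that add atoms: triisopropylsilyl trifluoromethanesulfonate, CC(C)[Si](OS(=O)(=O)C(F)(F)F)(C(C)C)C(C)C
Why: Ynolate formation by cleavage of an ester dianion: two reductive bromine–lithium exchanges on the α,α-dibromo ester give the dianion, which expels ethoxide to 12, and the hard, bulky silyl triflate should then silylate on oxygen to the siloxyalkyne. The electron-transfer reagent replaces tert-butyllithium, and the second equivalent of silyl triflate consumes the ethoxide that is released.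

Step 5
Reactants: 10 benzyl (E)-3-(2-diazoacetyl)hex-2-enoate; 13 triisopropylsiloxyethyne (1.5 equiv)
Product: 18 benzyl 2-hydroxy-6-propyl-4-(triisopropylsilyloxy)benzoate, via vinylketene 14 (not isolated), via siloxycyclobutenone 15 (not isolated), via dienylketene 16 (not isolated), via cyclohexadienone 17 (not isolated)
Conditions: hν (300 nm), ClCH2CH2Cl, rt; then 80 °C
Reagents that add atoms: none
Why: This is the Danheiser benzannulation in its photochemical Wolff variant, whose closest known reaction type is the union of α-diazo enones with trialkylsiloxyalkynes to give resorcinol monosilyl ethers. Excitation of 10 expels dinitrogen with a 1,2-shift of the alkenyl carbon (bond C5–C6) to give vinylketene 14, whose carbonyl carbon is attacked by the nucleophilic CH terminus of 13 in a (2+2) cycloaddition (bonds C2–C3 and C4–C5) to give 15. Reversible thermal 4π electrocyclic opening of 15 gives dienylketene 16, which closes ring B by a thermally allowed disrotatory 6π electrocyclization (bond C1–C2) to 17, and tautomerization aromatizes this to 18. No stereocentre survives, because the sp3 carbons of 15 and 17 are transient and are lost on aromatization. The selectivity needed is regiochemical and is secured by the polarization of the ynol ether: the oxygen lone pair makes the unsubstituted carbon the nucleophile and the ketene carbonyl carbon is the only strong electrophile, so the ketene oxygen becomes the C2 hydroxyl and the siloxy carbon becomes C4. The E alkene of 10 keeps the ester on the outside of the closing triene and away from the ketene, and the ester raises the electrophilicity of 14 toward the electron-rich alkyne. The product is a chelated salicylate, which should be a poor nucleophile toward residual ketene and should dissipate absorbed light by internal proton transfer; the final heating converts any remaining 15.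

Step 6
Reactants: 18 benzyl 2-hydroxy-6-propyl-4-(triisopropylsilyloxy)benzoate
Product: 19 benzyl 2-methoxy-6-propyl-4-(triisopropylsilyloxy)benzoate
Conditions: MeI, K2CO3, acetone, 50 °C
Reagents that add atoms: iodomethane, CI
Why: Williamson O-methylation of the only free phenol. Anhydrous carbonate in acetone is basic enough for a chelated salicylate hydroxyl, and the hindered triisopropylsilyl aryl ether should tolerate it.

Step 7
Reactants: 19 benzyl 2-methoxy-6-propyl-4-(triisopropylsilyloxy)benzoate
Product: 20 benzyl 4-hydroxy-2-methoxy-6-propylbenzoate
Conditions: Bu4NF, AcOH, THF, 0 °C
Reagents that add atoms: none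
Why: Fluoride-induced cleavage of the aryl silyl ether, driven by the Si–F bond. Acetic acid protonates the phenoxide as it forms, and the shielded benzyl ester is inert to fluoride.

Step 8
Reactants: 21 olivetol
Product: 23 2,4-dihydroxy-6-pentylbenzaldehyde, via aryliminium chloride 22 (not isolated)
Conditions: POCl3, DMF, 0 °C to rt; then H2O, 50 °C
Reagents that add atoms: N,N-dimethylformamide, CN(C)C=O; water, O
Why: Vilsmeier–Haack formylation of a resorcinol. The chloroiminium electrophile attacks the position para to one hydroxyl and ortho to the other in preference to the more crowded position between the two hydroxyls, and hydrolysis of 22 releases the aldehyde.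

Step 9
Reactants: 23 2,4-dihydroxy-6-pentylbenzaldehyde
Product: 24 2-hydroxy-4-methoxy-6-pentylbenzaldehyde
Conditions: MeI (1 equiv), K2CO3 (1 equiv), acetone, rt
Reagents that add atoms: iodomethane, CI
Why: Regioselective Williamson methylation. The 4-hydroxyl is para to the formyl group, more acidic and not hydrogen-bonded, whereas the 2-hydroxyl is locked in a chelate with the carbonyl, so one equivalent of base and electrophile should alkylate O-4.

Step 10
Reactants: 24 2-hydroxy-4-methoxy-6-pentylbenzaldehyde
Product: 25 2-(benzyloxy)-4-methoxy-6-pentylbenzaldehyde
Conditions: BnBr, K2CO3, DMF, 60 °C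
Reagents that add atoms: benzyl bromide, BrCc1ccccc1
Why: Williamson benzylation of the remaining chelated phenol under more forcing conditions, which installs the mask that is removed together with the ring B benzyl ester at the end.

Step 11
Reactants: 25 2-(benzyloxy)-4-methoxy-6-pentylbenzaldehyde
Product: 26 2-(benzyloxy)-4-methoxy-6-pentylbenzoic acid
Conditions: NaClO2, NaH2PO4, 2-methyl-2-butene, t-BuOH/H2O, rt
Reagents that add atoms: sodium chlorite, [Na+].[O-]Cl=O
Why: Pinnick (chlorite) oxidation of an aldehyde to the acid. The alkene scavenger removes hypochlorous acid so that the electron-rich ring is not chlorinated.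

Step 12
Reactants: 20 benzyl 4-hydroxy-2-methoxy-6-propylbenzoate; 26 2-(benzyloxy)-4-methoxy-6-pentylbenzoic acid
Product: 28 benzyl 4-{[2-(benzyloxy)-4-methoxy-6-pentylbenzoyl]oxy}-2-methoxy-6-propylbenzoate, via mixed trifluoroacetic anhydride 27 (not isolated)
Conditions: (CF3CO)2O, toluene, 0 °C to rt
Reagents that add atoms: none
Why: Esterification of a phenol through a mixed carboxylic–trifluoroacetic anhydride. The electron-rich, di-ortho-substituted acyl group of 27 ionizes readily toward an acylium-like species that the unhindered C4 hydroxyl of 20 captures, so a hindered acid is joined to a phenol without base that could endanger the product ester.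

Step 13
Reactants: 28 benzyl 4-{[2-(benzyloxy)-4-methoxy-6-pentylbenzoyl]oxy}-2-methoxy-6-propylbenzoate
Product: 29 4-[(2-hydroxy-4-methoxy-6-pentylbenzoyl)oxy]-2-methoxy-6-propylbenzoic acid
Conditions: H2 (1 atm), Pd/C, EtOAc, rt
Reagents that add atoms: none
Why: Catalytic hydrogenolysis cleaves the benzyl ether and the benzyl ester in one neutral operation. The aryl ester, the methyl ethers and the arenes are not reduced under these conditions, and the acid is liberated without acid or base.

## Compound list

1 | butyltriphenylphosphonium bromide | CCCC[P+](c1ccccc1)(c1ccccc1)c1ccccc1.[Br-] | starting material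
2 | acetyl chloride | CC(Cl)=O | starting material
3 | butylidenetriphenylphosphorane | CCCC=P(c1ccccc1)(c1ccccc1)c1ccccc1 | intermediate
4 | (2-oxohexan-3-yl)triphenylphosphonium chloride | CCCC(C(C)=O)[P+](c1ccccc1)(c1ccccc1)c1ccccc1.[Cl-] | intermediate
5 | 3-(triphenylphosphoranylidene)hexan-2-one | CCCC(C(C)=O)=P(c1ccccc1)(c1ccccc1)c1ccccc1 | intermediate
6 | benzyl glyoxylate (benzyl 2-oxoacetate) | O=CC(=O)OCc1ccccc1 | starting material
7 | benzyl (E)-3-acetylhex-2-enoate | CCC/C(C(C)=O)=C\C(=O)OCc1ccccc1 | intermediate
8 | lithium (3E)-5-(benzyloxy)-5-oxo-3-propylpenta-1,3-dien-2-olate | [Li+].[O-]C(=C)/C(CCC)=C/C(=O)OCc1ccccc1 | intermediate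
9 | benzyl (E)-3-(4,4,4-trifluoro-3-oxobutanoyl)hex-2-enoate | CCC/C(C(=O)CC(=O)C(F)(F)F)=C\C(=O)OCc1ccccc1 | intermediate
10 | benzyl (E)-3-(2-diazoacetyl)hex-2-enoate | CCC/C(C(=O)C=[N+]=[N-])=C\C(=O)OCc1ccccc1 | intermediate
11 | ethyl dibromoacetate | CCOC(=O)C(Br)Br | starting material
12 | lithium ethynolate | [Li+].[O-]C#C | intermediate
13 | triisopropylsiloxyethyne | C#CO[Si](C(C)C)(C(C)C)C(C)C | intermediate
14 | benzyl (E)-3-(2-oxoethenyl)hex-2-enoate | CCC/C(C=C=O)=C\C(=O)OCc1ccccc1 | intermediate
15 | benzyl (E)-3-[2-oxo-4-(triisopropylsilyloxy)cyclobut-3-en-1-yl]hex-2-enoate, racemic | CCC/C(C1C(=O)C=C1O[Si](C(C)C)(C(C)C)C(C)C)=C\C(=O)OCc1ccccc1 | intermediate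
16 | benzyl (2E,4E)-7-oxo-3-propyl-5-(triisopropylsilyloxy)hepta-2,4,6-trienoate | CCC/C(=C\C(=O)OCc1ccccc1)/C=C(\C=C=O)O[Si](C(C)C)(C(C)C)C(C)C | intermediate
17 | benzyl 2-oxo-6-propyl-4-(triisopropylsilyloxy)cyclohexa-3,5-diene-1-carboxylate, racemic | CCCC1=CC(O[Si](C(C)C)(C(C)C)C(C)C)=CC(=O)C1C(=O)OCc1ccccc1 | intermediate
18 | benzyl 2-hydroxy-6-propyl-4-(triisopropylsilyloxy)benzoate | CCCc1cc(O[Si](C(C)C)(C(C)C)C(C)C)cc(O)c1C(=O)OCc1ccccc1 | intermediate
19 | benzyl 2-methoxy-6-propyl-4-(triisopropylsilyloxy)benzoate | CCCc1cc(O[Si](C(C)C)(C(C)C)C(C)C)cc(OC)c1C(=O)OCc1ccccc1 | intermediate
20 | benzyl 4-hydroxy-2-methoxy-6-propylbenzoate | CCCc1cc(O)cc(OC)c1C(=O)OCc1ccccc1 | intermediate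
21 | olivetol (5-pentylbenzene-1,3-diol) | CCCCCc1cc(O)cc(O)c1 | starting material
22 | [(2,4-dihydroxy-6-pentylphenyl)methylidene]dimethylammonium chloride | CCCCCc1cc(O)cc(O)c1C=[N+](C)C.[Cl-] | intermediate
23 | 2,4-dihydroxy-6-pentylbenzaldehyde | CCCCCc1cc(O)cc(O)c1C=O | intermediate
24 | 2-hydroxy-4-methoxy-6-pentylbenzaldehyde | CCCCCc1cc(OC)cc(O)c1C=O | intermediate
25 | 2-(benzyloxy)-4-methoxy-6-pentylbenzaldehyde | CCCCCc1cc(OC)cc(OCc2ccccc2)c1C=O | intermediate
26 | 2-(benzyloxy)-4-methoxy-6-pentylbenzoic acid | CCCCCc1cc(OC)cc(OCc2ccccc2)c1C(=O)O | intermediate
27 | 2-(benzyloxy)-4-methoxy-6-pentylbenzoic trifluoroacetic anhydride | CCCCCc1cc(OC)cc(OCc2ccccc2)c1C(=O)OC(=O)C(F)(F)F | intermediate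
28 | benzyl 4-{[2-(benzyloxy)-4-methoxy-6-pentylbenzoyl]oxy}-2-methoxy-6-propylbenzoate | CCCCCc1cc(OC)cc(OCc2ccccc2)c1C(=O)Oc1cc(CCC)c(C(=O)OCc2ccccc2)c(OC)c1 | intermediate
29 | 4-[(2-hydroxy-4-methoxy-6-pentylbenzoyl)oxy]-2-methoxy-6-propylbenzoic acid | CCCCCc1cc(OC)cc(O)c1C(=O)Oc1cc(CCC)c(C(=O)O)c(OC)c1 | target

## Step count and least certain steps

Total step count: 13. Longest linear sequence: 8 steps, namely steps 1, 2, 3, 5, 6, 7, 12 and 13, from 1 to 29. The ring A branch, steps 8 to 11, joins it at step 12, and the alkyne branch, step 4, joins it at step 5.

Step 5 (key step).
- What may go wrong: the alkene can isomerize from E to Z under irradiation, before or after the Wolff rearrangement. The ketene can then be trapped within the molecule by the now-cis ester carbonyl, or, if bimolecular capture by 13 is slow, it can dimerize or acylate the product phenol. The thermal conversion of 15 may also stall. The cause is that a ketene carrying a conjugated ester has fast unimolecular outlets that compete with the desired intermolecular (2+2) event.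
- Fallback: a polar ring synthesis that replaces steps 1 to 5. It therefore sets out from no numbered compound of the route but from purchased (E)-hept-3-en-2-one F1 and dibenzyl malonate F2, and it comes back to the route at 18. Michael addition of F2 to F1, followed by Claisen cyclization of the methyl ketone onto one ester under NaOCH2Ph in benzyl alcohol and THF, should give benzyl 2,4-dioxo-6-propylcyclohexane-1-carboxylate F3. Bromination and dehydrobromination of F3 with Br2 in DMF should aromatize it to benzyl 2,4-dihydroxy-6-propylbenzoate F4. Silylation of F4 with iPr3SiCl and imidazole should then occur at the free, more acidic 4-hydroxyl and not at the chelated 2-hydroxyl, which gives 18.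

Step 4.
- What may go wrong: proton transfer from the acidic CHBr2 hydrogen of 11 to the anionic intermediates can compete with reductive carbon–bromine cleavage. The unsubstituted ynolate 12 may be silylated at its unhindered carbon, which leads toward a silylketene, and not at oxygen. The volatile product can also be lost on isolation.
- Fallback: an alkyl ynol ether in place of the silyl one, with a correspondingly different deprotection; it sets out from 10 and comes back to the route at 20. Potassium tert-butoxide and purchased trichloroethylene F5 should give (E)-1-(tert-butoxy)-1,2-dichloroethene F6. Two equivalents of butyllithium followed by an aqueous quench should convert F6 into tert-butoxyethyne F7, which is kept cold because it fragments thermally on warming. Irradiation of 10 with F7 as in step 5, with the excess of F7 evaporated before the heating stage, should give benzyl 4-(tert-butoxy)-2-hydroxy-6-propylbenzoate F8. Methylation of F8 with MeI and K2CO3 should give benzyl 4-(tert-butoxy)-2-methoxy-6-propylbenzoate F9, and trifluoroacetic acid in CH2Cl2 at 0 °C should cleave the tert-butyl aryl ether of F9 to give 20.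

Step 3.
- What may go wrong: the kinetic enolate 8 can add in conjugate fashion to the doubly activated alkene of a second molecule of 7 before it is trifluoroacetylated, which leads to oligomers. Base-induced isomerization of the alkene is a second risk.
- Fallback: a route without a strong base that sets out from 7 and comes back at 10. Soft enolization of 7 with Me3SiOTf and Et3N should give benzyl (E)-3-[1-(trimethylsilyloxy)ethenyl]hex-2-enoate F10. N-Bromosuccinimide should convert F10 into benzyl (E)-3-(2-bromoacetyl)hex-2-enoate F11. N,N'-Ditosylhydrazine and DBU should then displace the bromide of F11 and eliminate two sulfinates, the known conversion of bromoacetyl into diazoacetyl compounds, to give 10.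

Step 12.
- What may go wrong: acyl transfer from a di-ortho-substituted donor to a phenol deactivated by a para ester may be slow. Trifluoroacetylation of 20 may then compete, and the acylium-like intermediate may shed the neighbouring benzyl group under the acidic conditions.
- Fallback: base-mediated acylation with a discrete acyl halide, which sets out from 26 and comes back at 28. Oxalyl chloride with catalytic DMF should give 2-(benzyloxy)-4-methoxy-6-pentylbenzoyl chloride F12, and F12 is then combined with 20, Et3N and catalytic 4-(dimethylamino)pyridine in CH2Cl2.

Step 6.
- What may go wrong: carbonate or the phenoxide may attack silicon, so that the silyl group is lost or migrates and O-4 is then methylated, which erodes the differentiation of the two oxygens. Alkylation of the chelated phenol may also be slow.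
- Fallback: a neutral redox condensation in place of phenoxide alkylation, which sets out from 18 and comes back at 19. Mitsunobu methylation with methanol, PPh3 and diisopropyl azodicarboxylate in THF activates the alcohol and involves no base that can attack silicon. It makes no new compound.

## Further compounds

F1 | step 5 | (E)-hept-3-en-2-one | CCC/C=C/C(C)=O
F2 | step 5 | dibenzyl malonate | O=C(CC(=O)OCc1ccccc1)OCc1ccccc1
F3 | step 5 | benzyl 2,4-dioxo-6-propylcyclohexane-1-carboxylate, mixture of stereoisomers and enol forms | CCCC1CC(=O)CC(=O)C1C(=O)OCc1ccccc1
F4 | step 5 | benzyl 2,4-dihydroxy-6-propylbenzoate | CCCc1cc(O)cc(O)c1C(=O)OCc1ccccc1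
F5 | step 4 | trichloroethylene | ClC=C(Cl)Cl
F6 | step 4 | (E)-1-(tert-butoxy)-1,2-dichloroethene | CC(C)(C)O/C(Cl)=C\Cl
F7 | step 4 | tert-butoxyethyne | CC(C)(C)OC#C
F8 | step 4 | benzyl 4-(tert-butoxy)-2-hydroxy-6-propylbenzoate | CCCc1cc(OC(C)(C)C)cc(O)c1C(=O)OCc1ccccc1
F9 | step 4 | benzyl 4-(tert-butoxy)-2-methoxy-6-propylbenzoate | CCCc1cc(OC(C)(C)C)cc(OC)c1C(=O)OCc1ccccc1
F10 | step 3 | benzyl (E)-3-[1-(trimethylsilyloxy)ethenyl]hex-2-enoate | CCC/C(C(=C)O[Si](C)(C)C)=C\C(=O)OCc1ccccc1
F11 | step 3 | benzyl (E)-3-(2-bromoacetyl)hex-2-enoate | CCC/C(C(=O)CBr)=C\C(=O)OCc1ccccc1
F12 | step 12 | 2-(benzyloxy)-4-methoxy-6-pentylbenzoyl chloride | CCCCCc1cc(OC)cc(OCc2ccccc2)c1C(Cl)=O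
F0 | step 6 | none | none
A1 | alternative 1 | 2-(benzyloxy)-1-iodo-4-methoxybenzene | COc1ccc(I)c(OCc2ccccc2)c1
A2 | alternative 1 | 1-iodopentane | CCCCCI
A3 | alternative 1 | benzyl 4-(formyloxy)-2-methoxy-6-propylbenzoate | CCCc1cc(OC=O)cc(OC)c1C(=O)OCc1ccccc1
A4 | alternative 1 | benzyl 4-{[2-(benzyloxy)-4-methoxy-6-pentylbenzoyl]oxy}-2-methoxy-6-propylbenzoate | CCCCCc1cc(OC)cc(OCc2ccccc2)c1C(=O)Oc1cc(CCC)c(C(=O)OCc2ccccc2)c(OC)c1
A5 | alternative 2 | 6-(2,4-dioxononyl)-2,2-dimethyl-4H-1,3-dioxin-4-one | CCCCCC(=O)CC(=O)CC1=CC(=O)OC(C)(C)O1
A6 | alternative 2 | 7-hydroxy-2,2-dimethyl-5-pentyl-4H-1,3-benzodioxin-4-one | CCCCCc1cc(O)cc2OC(C)(C)OC(=O)c12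
A7 | alternative 2 | 7-methoxy-2,2-dimethyl-5-pentyl-4H-1,3-benzodioxin-4-one | CCCCCc1cc(OC)cc2OC(C)(C)OC(=O)c12
A8 | alternative 3 | (3-fluoro-5-methoxyphenoxy)triisopropylsilane | COc1cc(F)cc(O[Si](C(C)C)(C(C)C)C(C)C)c1
A9 | alternative 3 | propylmagnesium bromide | CCC[Mg]Br
A10 | alternative 3 | 2-methoxy-6-propyl-4-(triisopropylsilyloxy)benzoic acid | CCCc1cc(O[Si](C(C)C)(C(C)C)C(C)C)cc(OC)c1C(=O)O
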